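**Retrosynthetic overview**

1. The strategy rests on the vicinal oxygen pair on adjacent carbons C8 (acyloxy CH, next to ring-fusion C7) and C9 (allylic carbinol CH) of ring A, the ten-membered carbocycle. This is a pinacol retron, so ring A is cut between C8 and C9 to give cis-lactone dialdehyde 18.
2. The C8–O ester bond to (2S,3S)-epoxyangelic acid 29 and the C11=C13 exo-methylene are added after ring closure, because an acrylate would be reduced by low-valent titanium.
3. Ring B (cis-γ-lactone O–C6–C7–C11–C12) comes from an auxiliary-controlled anti-aldol union of C6 and C7 (enal 10 plus succinate thioimide 13), followed by lactonisation.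
4. Enal 10 (4E and 1(10)Z alkenes) comes from geraniol by cleavage of the terminal alkene and Still–Gennari olefination. Acid 29 (ring C, the oxirane) comes from methyl angelate by Sharpless epoxidation.
5. Order of ring formation: ring C (separate fragment), ring B (step 11), ring A (step 14).

Key step: step 14

Numbering: germacrane locants are used throughout (C6 lactone O–CH, C7 ring fusion, C8 and C9 oxygenated carbons, C11 lactone α-carbon, C12 lactone carbonyl, C13 exo-methylene).

Assumption: in the MgBr2·OEt2-catalysed anti-aldol (step 10) the thioimide is taken to react through its non-chelated (Z)-enolate, so that the (4S)-benzyl auxiliary gives 7S; if the sense proves opposite, the (4R)-auxiliary is used in the same sequence.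

**Route**

Step 1
Reactants: 1 geraniol
Product: 2 geranyl 4-methoxybenzyl ether
Conditions: NaH, 4-methoxybenzyl chloride, Bu4NI (cat.), THF/DMF, 0 °C to rt
Reagents that add atoms: 4-methoxybenzyl chloride, COc1ccc(CCl)cc1
Why: Williamson etherification of the primary allylic alkoxide gives an ether that survives the oxidative cleavage, the olefination and the hydride reduction and is later removed oxidatively beside a silyl ether.

Step 2
Reactants: 2 geranyl 4-methoxybenzyl ether
Product: 3 racemic 6,7-epoxygeranyl 4-methoxybenzyl ether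
Conditions: mCPBA, NaHCO3, CH2Cl2, −20 to 0 °C
Reagents that add atoms: 3-chloroperoxybenzoic acid, OOC(=O)c1cccc(Cl)c1
Why: Prilezhaev epoxidation should take the more electron-rich terminal trisubstituted alkene, because the 2,3-alkene is deactivated inductively by the allylic oxygen; the epoxide configuration is irrelevant since the carbon is cleaved next.

Step 3
Reactants: 3 racemic 6,7-epoxygeranyl 4-methoxybenzyl ether
Product: 4 (4E)-6-(4-methoxybenzyloxy)-4-methylhex-4-enal
Conditions: H5IO6, THF/H2O, 0 °C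
Reagents that add atoms: none
Why: Periodic acid hydrolyses the epoxide in situ and cleaves the resulting glycol (Malaprade cleavage) to the aldehyde and acetone without touching the remaining trisubstituted alkene.

Step 4
Reactants: 4 (4E)-6-(4-methoxybenzyloxy)-4-methylhex-4-enal; 5 ethyl 2-[bis(2,2,2-trifluoroethoxy)phosphoryl]propanoate
Product: 6 ethyl (2Z,6E)-8-(4-methoxybenzyloxy)-2,6-dimethylocta-2,6-dienoate
Conditions: KN(SiMe3)2, 18-crown-6, THF, −78 °C
Reagents that add atoms: none
Why: Still–Gennari olefination: the electron-poor trifluoroethyl phosphonate with a dissociated potassium counter-ion makes elimination from the kinetic adduct fast, which should give the (Z)-2-methyl enoate that becomes the 1(10)Z alkene.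

Step 5
Reactants: 6 ethyl (2Z,6E)-8-(4-methoxybenzyloxy)-2,6-dimethylocta-2,6-dienoate
Product: 7 (2Z,6E)-8-(4-methoxybenzyloxy)-2,6-dimethylocta-2,6-dien-1-ol
Conditions: i-Bu2AlH, CH2Cl2, −78 °C; Rochelle salt work-up
Reagents that add atoms: none
Why: 1,2-Reduction of the conjugated ester by the aluminium hydride gives the allylic alcohol (C9–OH) with the Z geometry retained.

Step 6
Reactants: 7 (2Z,6E)-8-(4-methoxybenzyloxy)-2,6-dimethylocta-2,6-dien-1-ol
Product: 8 (2Z,6E)-1-(tert-butyldimethylsilyloxy)-8-(4-methoxybenzyloxy)-2,6-dimethylocta-2,6-diene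
Conditions: TBSCl, imidazole, CH2Cl2, 0 °C to rt
Reagents that add atoms: tert-butylchlorodimethylsilane, CC(C)(C)[Si](C)(C)Cl
Why: Standard imidazole-promoted silylation of the primary alcohol gives an O9 protecting group orthogonal to the 4-methoxybenzyl ether.

Step 7
Reactants: 8 (2Z,6E)-1-(tert-butyldimethylsilyloxy)-8-(4-methoxybenzyloxy)-2,6-dimethylocta-2,6-diene
Product: 9 (2E,6Z)-8-(tert-butyldimethylsilyloxy)-3,7-dimethylocta-2,6-dien-1-ol
Conditions: DDQ, CH2Cl2/pH 7 phosphate buffer, 0 °C
Reagents that add atoms: none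
Why: Oxidative cleavage of the 4-methoxybenzyl ether (hydride abstraction by DDQ and hydrolysis of the oxocarbenium ion) frees the C6 alcohol while the silyl ether is stable in the buffered two-phase medium.

Step 8
Reactants: 9 (2E,6Z)-8-(tert-butyldimethylsilyloxy)-3,7-dimethylocta-2,6-dien-1-ol
Product: 10 (2E,6Z)-8-(tert-butyldimethylsilyloxy)-3,7-dimethylocta-2,6-dienal
Conditions: activated MnO2, CH2Cl2, rt
Reagents that add atoms: none
Why: Heterogeneous MnO2 oxidation of the allylic alcohol gives the (E)-enal (C6 aldehyde) without E/Z isomerisation, as in the geraniol-to-geranial case.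

Step 9
Reactants: 11 (4S)-4-benzyl-1,3-thiazolidine-2-thione; 12 methyl 4-chloro-4-oxobutanoate
Product: 13 methyl 4-[(4S)-4-benzyl-2-thioxo-1,3-thiazolidin-3-yl]-4-oxobutanoate
Conditions: Et3N, DMAP (cat.), CH2Cl2, 0 °C to rt
Reagents that add atoms: none
Why: N-Acylation of the thiazolidinethione by the acid chloride gives the succinate thioimide, in which only the CH2 next to the thioimide (future C7) is readily enolised.

Step 10
Reactants: 13 methyl 4-[(4S)-4-benzyl-2-thioxo-1,3-thiazolidin-3-yl]-4-oxobutanoate; 10 (2E,6Z)-8-(tert-butyldimethylsilyloxy)-3,7-dimethylocta-2,6-dienal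
Product: 14 methyl (3S,4S,5E,9Z)-3-{[(4S)-4-benzyl-2-thioxo-1,3-thiazolidin-3-yl]carbonyl}-11-(tert-butyldimethylsilyloxy)-6,10-dimethyl-4-(trimethylsilyloxy)undeca-5,9-dienoate (6S,7S anti adduct)
Conditions: MgBr2·OEt2 (10–20 mol %), Et3N, TMSCl, EtOAc, rt
Reagents that add atoms: chlorotrimethylsilane, C[Si](C)(C)Cl
Why: Evans magnesium-halide-catalysed direct anti-aldol reaction: soft enolisation of the thioimide α-CH2 gives the (Z)-enolate, which adds reversibly to the enal (no α-hydrogen) through a boat-like transition state and is trapped by silylation, the (4S)-benzyl group fixing the enolate face so that the C6–C7 bond should form with 6S and 7S (anti).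

Step 11
Reactants: 14 methyl (3S,4S,5E,9Z)-3-{[(4S)-4-benzyl-2-thioxo-1,3-thiazolidin-3-yl]carbonyl}-11-(tert-butyldimethylsilyloxy)-6,10-dimethyl-4-(trimethylsilyloxy)undeca-5,9-dienoate
Product: 16 (4S)-4-benzyl-3-{[(2S,3S)-2-[(1E,5Z)-7-hydroxy-2,6-dimethylhepta-1,5-dien-1-yl]-5-oxooxolan-3-yl]carbonyl}-1,3-thiazolidine-2-thione (cis-lactone), via hydroxy ester 15 (not isolated)
Conditions: HF·pyridine, pyridine, THF, 0 °C to rt; then PPTS, 4 Å MS, PhMe, 50 °C
Reagents that add atoms: none
Why: Buffered fluoride cleavage of both silyl ethers avoids ionising the allylic C6 carbinol, and acid-catalysed lactonisation of the γ-hydroxy methyl ester then closes ring B; the anti aldol relationship maps onto the cis-4,5-disubstituted lactone and no stereocentre is touched.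

Step 12
Reactants: 16 (4S)-4-benzyl-3-{[(2S,3S)-2-[(1E,5Z)-7-hydroxy-2,6-dimethylhepta-1,5-dien-1-yl]-5-oxooxolan-3-yl]carbonyl}-1,3-thiazolidine-2-thione
Product: 17 (4R,5S)-4-(hydroxymethyl)-5-[(1E,5Z)-7-hydroxy-2,6-dimethylhepta-1,5-dien-1-yl]oxolan-2-one (cis)
Conditions: NaBH4, THF/H2O, 0 °C; NH4Cl quench
Reagents that add atoms: none
Why: Chemoselective borohydride reduction: the highly activated N-acylthiazolidinethione is reduced to the primary alcohol (C8) with release of the auxiliary, while the γ-lactone is inert to NaBH4 at 0 °C; the change of the C7 descriptor is only a change of priorities.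

Step 13
Reactants: 17 (4R,5S)-4-(hydroxymethyl)-5-[(1E,5Z)-7-hydroxy-2,6-dimethylhepta-1,5-dien-1-yl]oxolan-2-one
Product: 18 (2S,3S)-2-[(1E,5Z)-2,6-dimethyl-7-oxohepta-1,5-dien-1-yl]-5-oxooxolane-3-carbaldehyde (cis-lactone dialdehyde)
Conditions: Dess–Martin periodinane, NaHCO3, CH2Cl2, 0 °C to rt; filtered and used at once
Reagents that add atoms: none
Why: Dess–Martin oxidation of both primary alcohols under buffered, amine-free conditions, chosen so that the epimerisable C7 centre, the β-acyloxy aldehyde and the (Z)-enal are not exposed to base.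

Step 14
Reactants: 18 (2S,3S)-2-[(1E,5Z)-2,6-dimethyl-7-oxohepta-1,5-dien-1-yl]-5-oxooxolane-3-carbaldehyde
Product: 19 (3aR,4R,5R,6Z,10E,11aS)-4,5-dihydroxy-6,10-dimethyl-3a,4,5,8,9,11a-hexahydrocyclodeca[b]furan-2(3H)-one (8R,9R threo diol)
Conditions: TiCl3(DME)1.5, Zn–Cu couple, DME, reflux (reagent formation); then 18 by syringe pump at 25 °C under high dilution; aq. K2CO3 work-up
Reagents that add atoms: none
Why: Low-valent titanium made from TiCl3(DME)1.5 and Zn–Cu transfers one electron to each carbonyl, and the two titanium-bound ketyls, held together on the metal surface under slow addition, combine at C8 and C9; this is a McMurry-type intramolecular pinacol coupling of a dialdehyde, which stops at the diol because deoxygenation needs reflux. Ring A is closed end to end as a ten-membered carbocycle by this radical–radical C8–C9 bond formation, with both oxygens exocyclic, pre-organised by the cis-lactone ring B and by the 4E and 1(10)Z alkenes. C8 should be set by the adjacent C7 centre: the C8 ketyl reacts in a Felkin–Anh-type arrangement with the C7–C6 bond anti to the forming bond and the small H7 next to the incoming C9, which gives 8R. C9 should be set relative to C8 by the preference of the two bulky titanium alkoxides for an anti (threo) arrangement, since a cis-titanadioxolane chelate is strained in the ten-membered ring, which gives 9R. The step needs coupling at the enal carbonyl carbon and not at C1 (which would make an eight-membered ring), and retention of the (Z)-enal and of the C7 configuration; the higher spin density at the titanium-bound carbonyl carbon, the ring size, the non-basic medium and the low temperature are relied on for these.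

Step 15
Reactants: 19 (3aR,4R,5R,6Z,10E,11aS)-4,5-dihydroxy-6,10-dimethyl-3a,4,5,8,9,11a-hexahydrocyclodeca[b]furan-2(3H)-one
Product: 21 9-O-triethylsilyl-8-O-trimethylsilyl bis-ether of 19, via O9-triethylsilyl ether 20 (not isolated)
Conditions: TESCl (1.05 equiv), imidazole, DMF, −20 °C; then TMSCl, 0 °C
Reagents that add atoms: chlorotriethylsilane, CC[Si](Cl)(CC)CC; chlorotrimethylsilane, C[Si](C)(C)Cl
Why: Sterically controlled silylation: the allylic C9–OH is flanked by the planar C10 and should react first with the bulkier silyl chloride, whereas C8–OH sits between the ring-fusion methine C7 and C9 and is then capped with the small, labile trimethylsilyl group so that no free alkoxide can translactonise onto C12 in the next step.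

Step 16
Reactants: 21 9-O-triethylsilyl-8-O-trimethylsilyl bis-ether of 19
Product: 22 11-(dimethylaminomethyl) lactone (C11 epimers; used crude)
Conditions: LiN(i-Pr)2, THF, −78 °C; then dimethyl(methylidene)ammonium iodide, −78 to 0 °C
Reagents that add atoms: dimethyl(methylidene)ammonium iodide (Eschenmoser's salt), C=[N+](C)C.[I-]
Why: Mannich reaction of the lithium lactone enolate (C11 is the only acidic C–H left) with Eschenmoser's salt; the C11 configuration does not matter because the centre becomes sp2 in step 17.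

Step 17
Reactants: 22 11-(dimethylaminomethyl) lactone
Product: 25 (3aR,4R,5R,6Z,10E,11aS)-4-hydroxy-6,10-dimethyl-3-methylidene-5-(triethylsilyloxy)-3a,4,5,8,9,11a-hexahydrocyclodeca[b]furan-2(3H)-one, via ammonium iodide 23 (not isolated), via O8-silylated methylene lactone 24 (not isolated)
Conditions: MeI, CH2Cl2, rt; aq. NaHCO3/EtOAc; then PPTS, MeOH, 0 °C
Reagents that add atoms: none
Why: Exhaustive N-methylation and mild-base E1cB (Hofmann-type) loss of trimethylamine give the exocyclic C11=C13 alkene (standard α-methylenation of a lactone), and brief PPTS/MeOH solvolysis then removes the labile O8 trimethylsilyl group while the O9 triethylsilyl ether stays.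

Step 18
Reactants: 26 methyl angelate [methyl (2Z)-2-methylbut-2-enoate]
Product: 27 (2Z)-2-methylbut-2-en-1-ol
Conditions: i-Bu2AlH, Et2O, −78 to 0 °C
Reagents that add atoms: none
Why: 1,2-Reduction of the conjugated ester by the aluminium hydride gives the (Z)-allylic alcohol without isomerisation to the tiglyl series.

Step 19
Reactants: 27 (2Z)-2-methylbut-2-en-1-ol
Product: 28 [(2R,3S)-2,3-dimethyloxiran-2-yl]methanol
Conditions: Ti(OiPr)4 (cat.), D-(−)-diethyl tartrate (cat.), t-BuOOH, 4 Å MS, CH2Cl2, −20 °C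
Reagents that add atoms: tert-butyl hydroperoxide, CC(C)(C)OO
Why: Sharpless asymmetric epoxidation: the D-(−)-tartrate catalyst should deliver oxygen to the face that gives the 2R epoxy alcohol (mirror of the 2S sense of natural L-(+)-tartrate with primary allylic alcohols), and syn addition keeps CH2OH and the C3 methyl cis, which fixes 3S.

Step 20
Reactants: 28 [(2R,3S)-2,3-dimethyloxiran-2-yl]methanol
Product: 29 (2S,3S)-2,3-dimethyloxirane-2-carboxylic acid (epoxyangelic acid)
Conditions: RuCl3·xH2O (cat.), NaIO4, MeCN/CCl4/H2O, rt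
Reagents that add atoms: sodium periodate, [Na+].[O-]I(=O)(=O)=O; water, O
Why: Catalytic ruthenium tetroxide oxidation (RuCl3/NaIO4) takes the primary alcohol through the aldehyde hydrate to the acid without opening the epoxide; the descriptor at C2 changes from R to S only through the change of priorities.

Step 21
Reactants: 29 (2S,3S)-2,3-dimethyloxirane-2-carboxylic acid; 25 (3aR,4R,5R,6Z,10E,11aS)-4-hydroxy-6,10-dimethyl-3-methylidene-5-(triethylsilyloxy)-3a,4,5,8,9,11a-hexahydrocyclodeca[b]furan-2(3H)-one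
Product: 31 O9-triethylsilyl ether of the target, via mixed anhydride 30 (not isolated)
Conditions: 2,4,6-trichlorobenzoyl chloride, Et3N, THF, rt; then 25, DMAP, PhMe, 40 °C
Reagents that add atoms: none
Why: Yamaguchi esterification: DMAP attacks the less hindered carbonyl of the mixed anhydride and the acylpyridinium acylates the hindered C8 hydroxyl; the acid has no α-hydrogen and no alkene, so it cannot epimerise or isomerise, and O-acylation leaves C8 untouched.

Step 22
Reactants: 31 O9-triethylsilyl ether of the target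
Product: 32 CNP0318223.3 [(3aS,4R,5R,6Z,10E,11aS)-5-hydroxy-6,10-dimethyl-3-methylidene-2-oxo-2,3,3a,4,5,8,9,11a-octahydrocyclodeca[b]furan-4-yl (2S,3S)-2,3-dimethyloxirane-2-carboxylate]
Conditions: HF·pyridine, pyridine, THF, 0 °C
Reagents that add atoms: none
Why: Pyridine-buffered fluoride cleavage of the secondary triethylsilyl ether should leave the epoxide, the α-methylene lactone and the C8 ester intact, and the absence of base avoids acyl migration from O8 to O9.

**Compound list**

1 | geraniol | CC(C)=CCC/C(C)=C/CO | starting material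
2 | geranyl 4-methoxybenzyl ether | CC(C)=CCC/C(C)=C/COCc1ccc(OC)cc1 | intermediate
3 | racemic 6,7-epoxygeranyl 4-methoxybenzyl ether | CC1(C)OC1CC/C(C)=C/COCc2ccc(OC)cc2 | intermediate
4 | (4E)-6-(4-methoxybenzyloxy)-4-methylhex-4-enal | O=CCC/C(C)=C/COCc1ccc(OC)cc1 | intermediate
5 | ethyl 2-[bis(2,2,2-trifluoroethoxy)phosphoryl]propanoate | CCOC(=O)C(C)P(=O)(OCC(F)(F)F)OCC(F)(F)F | starting material
6 | ethyl (2Z,6E)-8-(4-methoxybenzyloxy)-2,6-dimethylocta-2,6-dienoate | CCOC(=O)/C(C)=C\CC/C(C)=C/COCc1ccc(OC)cc1 | intermediate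
7 | (2Z,6E)-8-(4-methoxybenzyloxy)-2,6-dimethylocta-2,6-dien-1-ol | OC/C(C)=C\CC/C(C)=C/COCc1ccc(OC)cc1 | intermediate
8 | (2Z,6E)-1-(tert-butyldimethylsilyloxy)-8-(4-methoxybenzyloxy)-2,6-dimethylocta-2,6-diene | CC(C)(C)[Si](C)(C)OC/C(C)=C\CC/C(C)=C/COCc1ccc(OC)cc1 | intermediate
9 | (2E,6Z)-8-(tert-butyldimethylsilyloxy)-3,7-dimethylocta-2,6-dien-1-ol | CC(C)(C)[Si](C)(C)OC/C(C)=C\CC/C(C)=C/CO | intermediate
10 | (2E,6Z)-8-(tert-butyldimethylsilyloxy)-3,7-dimethylocta-2,6-dienal | CC(C)(C)[Si](C)(C)OC/C(C)=C\CC/C(C)=C/C=O | intermediate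
11 | (4S)-4-benzyl-1,3-thiazolidine-2-thione | S=C1N[C@@H](Cc2ccccc2)CS1 | starting material
12 | methyl 4-chloro-4-oxobutanoate | COC(=O)CCC(Cl)=O | starting material
13 | methyl 4-[(4S)-4-benzyl-2-thioxo-1,3-thiazolidin-3-yl]-4-oxobutanoate | COC(=O)CCC(=O)N1C(=S)SC[C@@H]1Cc1ccccc1 | intermediate
14 | methyl (3S,4S,5E,9Z)-3-{[(4S)-4-benzyl-2-thioxo-1,3-thiazolidin-3-yl]carbonyl}-11-(tert-butyldimethylsilyloxy)-6,10-dimethyl-4-(trimethylsilyloxy)undeca-5,9-dienoate | COC(=O)C[C@H](C(=O)N1C(=S)SC[C@@H]1Cc1ccccc1)[C@@H](O[Si](C)(C)C)/C=C(\C)CC/C=C(/C)CO[Si](C)(C)C(C)(C)C | intermediate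
15 | methyl (3S,4S,5E,9Z)-3-{[(4S)-4-benzyl-2-thioxo-1,3-thiazolidin-3-yl]carbonyl}-4,11-dihydroxy-6,10-dimethylundeca-5,9-dienoate | COC(=O)C[C@H](C(=O)N1C(=S)SC[C@@H]1Cc1ccccc1)[C@@H](O)/C=C(\C)CC/C=C(/C)CO | intermediate
16 | (4S)-4-benzyl-3-{[(2S,3S)-2-[(1E,5Z)-7-hydroxy-2,6-dimethylhepta-1,5-dien-1-yl]-5-oxooxolan-3-yl]carbonyl}-1,3-thiazolidine-2-thione | C1C(=O)O[C@@H](/C=C(\C)CC/C=C(/C)CO)[C@H]1C(=O)N2C(=S)SC[C@@H]2Cc3ccccc3 | intermediate
17 | (4R,5S)-4-(hydroxymethyl)-5-[(1E,5Z)-7-hydroxy-2,6-dimethylhepta-1,5-dien-1-yl]oxolan-2-one | C1C(=O)O[C@@H](/C=C(\C)CC/C=C(/C)CO)[C@H]1CO | intermediate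
18 | (2S,3S)-2-[(1E,5Z)-2,6-dimethyl-7-oxohepta-1,5-dien-1-yl]-5-oxooxolane-3-carbaldehyde | C1C(=O)O[C@@H](/C=C(\C)CC/C=C(/C)C=O)[C@H]1C=O | intermediate
19 | (3aR,4R,5R,6Z,10E,11aS)-4,5-dihydroxy-6,10-dimethyl-3a,4,5,8,9,11a-hexahydrocyclodeca[b]furan-2(3H)-one | C1C(=O)O[C@H]2/C=C(\C)CC/C=C(/C)[C@@H](O)[C@H](O)[C@@H]12 | intermediate
20 | 9-O-triethylsilyl ether of 19 (8-OH free) | C1C(=O)O[C@H]2/C=C(\C)CC/C=C(/C)[C@@H](O[Si](CC)(CC)CC)[C@H](O)[C@@H]12 | intermediate
21 | 9-O-triethylsilyl-8-O-trimethylsilyl bis-ether of 19 | C1C(=O)O[C@H]2/C=C(\C)CC/C=C(/C)[C@@H](O[Si](CC)(CC)CC)[C@H](O[Si](C)(C)C)[C@@H]12 | intermediate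
22 | 11-(dimethylaminomethyl) derivative of 21 (C11 epimers) | CN(C)CC1C(=O)O[C@H]2/C=C(\C)CC/C=C(/C)[C@@H](O[Si](CC)(CC)CC)[C@H](O[Si](C)(C)C)[C@@H]12 | intermediate
23 | trimethylammonium iodide of 22 | C[N+](C)(C)CC1C(=O)O[C@H]2/C=C(\C)CC/C=C(/C)[C@@H](O[Si](CC)(CC)CC)[C@H](O[Si](C)(C)C)[C@@H]12.[I-] | intermediate
24 | 11(13)-methylene lactone with O8-trimethylsilyl and O9-triethylsilyl groups | C=C1C(=O)O[C@H]2/C=C(\C)CC/C=C(/C)[C@@H](O[Si](CC)(CC)CC)[C@H](O[Si](C)(C)C)[C@@H]12 | intermediate
25 | (3aR,4R,5R,6Z,10E,11aS)-4-hydroxy-6,10-dimethyl-3-methylidene-5-(triethylsilyloxy)-3a,4,5,8,9,11a-hexahydrocyclodeca[b]furan-2(3H)-one | C=C1C(=O)O[C@H]2/C=C(\C)CC/C=C(/C)[C@@H](O[Si](CC)(CC)CC)[C@H](O)[C@@H]12 | intermediate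
26 | methyl angelate [methyl (2Z)-2-methylbut-2-enoate] | C/C=C(/C)C(=O)OC | starting material
27 | (2Z)-2-methylbut-2-en-1-ol | C/C=C(/C)CO | intermediate
28 | [(2R,3S)-2,3-dimethyloxiran-2-yl]methanol | OC[C@@]1(C)O[C@H]1C | intermediate
29 | (2S,3S)-2,3-dimethyloxirane-2-carboxylic acid | OC(=O)[C@@]1(C)O[C@H]1C | intermediate
30 | (2S,3S)-2,3-dimethyloxirane-2-carboxylic 2,4,6-trichlorobenzoic anhydride | Clc1cc(Cl)c(C(=O)OC(=O)[C@@]2(C)O[C@H]2C)c(Cl)c1 | intermediate
31 | O9-triethylsilyl ether of the target | C=C1C(=O)O[C@H]2/C=C(\C)CC/C=C(/C)[C@@H](O[Si](CC)(CC)CC)[C@H](OC(=O)[C@@]3(C)O[C@H]3C)[C@@H]12 | intermediate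
32 | CNP0318223.3 | C=C1C(=O)O[C@H]2/C=C(\C)CC/C=C(/C)[C@@H](O)[C@H](OC(=O)[C@@]3(C)O[C@H]3C)[C@@H]12 | target

**Step count**

Total steps: 22. Longest linear sequence: 18 steps (1–8, 10–17, 21, 22, from geraniol).

**Steps most likely to fail**

Step 14 (pinacol macrocyclisation). The ketyl–ketyl coupling may close ring A with the two oxygens erythro, or as a mixture. Slow closure also exposes the β-acyloxy aldehyde to epimerisation and lets the delocalised enal ketyl rotate about C10–C1.

Step 10 (anti-aldol). Facial or anti/syn selectivity of the magnesium enolate with the β,β-disubstituted enal may be low, or the enal may be silylated at its vinylogous position under Et3N/TMSCl. The fallback sets out from 10 and comes back at 17; it uses a kinetic boron enolate and corrects C6 by inversion. Succinic anhydride is opened with allyl alcohol (DMAP) to 4-(allyloxy)-4-oxobutanoic acid F1. Its pivalic mixed anhydride acylates (4S)-4-benzyl-1,3-oxazolidin-2-one (Et3N, LiCl) to give the imide F2. The Evans boron aldol reaction of F2 with 10 (Bu2BOTf, i-Pr2NEt, CH2Cl2, −78 to 0 °C) gives the 6R,7S syn adduct F3, whose 7S centre follows the established sense of this auxiliary. Pd(PPh3)4/morpholine removes the allyl group to give the hydroxy acid F4. Mitsunobu lactonisation (PPh3, DIAD, THF, 0 °C) closes ring B with inversion at C6 to the cis-lactone imide F5. NaBH4 in THF/H2O cleaves the auxiliary reductively to the hydroxymethyl lactone silyl ether F6, and HF·pyridine/pyridine removes the silyl group to give 17.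

Step 13 (double oxidation to the dialdehyde). C7 may epimerise, the lactone carboxylate may be lost by β-elimination, or the enal may isomerise from Z to E during the double oxidation and handling. The fallback sets out from 16 and comes back at 18; C8 reaches the aldehyde level by reduction and is never an alcohol. i-Bu2AlH (2 equiv, CH2Cl2, −78 °C) half-reduces the activated thioimide of 16 directly to the hydroxy aldehyde F7, with release of the auxiliary and with the lactone kept. Activated MnO2 in CH2Cl2 then oxidises only the allylic C9 alcohol to give 18, which is used at once.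

**Further compounds**

F1 | step 10 | 4-(allyloxy)-4-oxobutanoic acid | C=CCOC(=O)CCC(=O)O
F2 | step 10 | allyl 4-[(4S)-4-benzyl-2-oxo-1,3-oxazolidin-3-yl]-4-oxobutanoate | C=CCOC(=O)CCC(=O)N1C(=O)OC[C@@H]1Cc1ccccc1
F3 | step 10 | allyl (3S,4R,5E,9Z)-3-{[(4S)-4-benzyl-2-oxo-1,3-oxazolidin-3-yl]carbonyl}-11-(tert-butyldimethylsilyloxy)-4-hydroxy-6,10-dimethylundeca-5,9-dienoate (syn adduct) | C=CCOC(=O)C[C@H](C(=O)N1C(=O)OC[C@@H]1Cc1ccccc1)[C@H](O)/C=C(\C)CC/C=C(/C)CO[Si](C)(C)C(C)(C)C
F4 | step 10 | (3S,4R,5E,9Z)-3-{[(4S)-4-benzyl-2-oxo-1,3-oxazolidin-3-yl]carbonyl}-11-(tert-butyldimethylsilyloxy)-4-hydroxy-6,10-dimethylundeca-5,9-dienoic acid | OC(=O)C[C@H](C(=O)N1C(=O)OC[C@@H]1Cc1ccccc1)[C@H](O)/C=C(\C)CC/C=C(/C)CO[Si](C)(C)C(C)(C)C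
F5 | step 10 | (4S)-4-benzyl-3-{[(2S,3S)-2-[(1E,5Z)-7-(tert-butyldimethylsilyloxy)-2,6-dimethylhepta-1,5-dien-1-yl]-5-oxooxolan-3-yl]carbonyl}-1,3-oxazolidin-2-one (cis-lactone) | C1C(=O)O[C@@H](/C=C(\C)CC/C=C(/C)CO[Si](C)(C)C(C)(C)C)[C@H]1C(=O)N2C(=O)OC[C@@H]2Cc3ccccc3
F6 | step 10 | (4R,5S)-5-[(1E,5Z)-7-(tert-butyldimethylsilyloxy)-2,6-dimethylhepta-1,5-dien-1-yl]-4-(hydroxymethyl)oxolan-2-one | C1C(=O)O[C@@H](/C=C(\C)CC/C=C(/C)CO[Si](C)(C)C(C)(C)C)[C@H]1CO
F7 | step 13 | (2S,3S)-2-[(1E,5Z)-7-hydroxy-2,6-dimethylhepta-1,5-dien-1-yl]-5-oxooxolane-3-carbaldehyde | C1C(=O)O[C@@H](/C=C(\C)CC/C=C(/C)CO)[C@H]1C=O
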